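## The problem

The target is a cross-conjugated cyclohexa-2,5-dienone. Ring atoms are numbered here C1 (carbonyl), C2 (bearing the (E)-propenyl group), C3–H, C4, C5–OMe, C6–H; the side chain is C7 (aryl-bearing CH), C8 (bonded to C4) and C9 (methyl). This numbering is used for all ring compounds below.

- The only stereocentre, C4, is fully substituted: it carries OMe, the (E)-1-arylprop-1-en-2-yl group and the two sp2 ring carbons C3 and C5. By CIP analysis of the given SMILES it is (S).
- No second stereocentre can control C4. In any flat precursor (quinone or phenol) the two faces at C4 differ only through the distant pair C3–H / C5–OMe, so enantioselection is the core problem.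
- C4 is a tertiary, triply allylic methyl ether. Acid ionises it to a cation delocalised into the ring and onto benzylic C7, so no acid may be used once C4 is set.
- The oxygen pattern (C1=O, C4–O, C5–OMe) is that of a 2-methoxy-1,4-benzoquinone. Its C4 carbonyl is the more electrophilic one, because C1=O is a vinylogous ester through C5=C6.
- The (E)-geometry of the trisubstituted C7=C8 bond must be fixed before C4–C8 is formed. A C2 propenyl group would make any quinone-stage intermediate a vinylquinone (diene and dienophile at once), so it is carried as an allyl group.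
- The feature that is used: the C2=C3 bond, flanked by C1=O and C4 and carrying H at C3, is the only dienophilic double bond of the corresponding quinone, since C5=C6 is switched off by the C5 methoxy group. It can be engaged in a [4+2] addition with cyclopentadiene and regenerated by cycloreversion. While it is engaged, C2 and C3 are stereocentres of a cup-shaped tricycle and the two faces of the C4 carbonyl become diastereotopic.

## Retrosynthesis

**18 ⇒ 17.** No bond is cut; the (E)-propenyl group at C2 is traced back to an allyl group. This avoids a vinylquinone earlier in the route. The forward reaction is a one-position double-bond migration into conjugation with the dienone, which must give the E isomer and leave C7=C8 alone.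

**17 ⇒ 16.** Cyclopentadiene (10) is added back across C2=C3 (bonds from C2 and C3 to the two bridgeheads). The gain is stereochemical: in 16 the stereocentre C4 sits next to the ring-fusion centre C3 in a rigid endo tricycle. The forward reaction is a thermal retro-Diels–Alder that must spare the tertiary ether.

**16 ⇒ 14 ⇒ 11 + 13.** The O–CH3 bond and then the C4–C8 bond are cut. The same C–C bond could be cut on the flat quinone (Alternative 1), but in 11 the concave face of the C4 carbonyl is covered by the etheno bridge, so an alkenyl metal must enter from the convex face. The C1 carbonyl is a vinylogous ester next to the quaternary C2 and should not compete. The alkenylcerium 13 carries the finished (E)-C7=C8 unit.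

**11 ⇒ 9 + 10.** This is the Diels–Alder disconnection and the point where absolute configuration enters. The precursor 9 is a flat, achiral C10 quinone; the product has four stereocentres. The forward reaction needs site selectivity (C2=C3 over C5=C6), endo selectivity and catalyst control of the face.

**9 ⇒ 8 ⇒ 6.** The quinone comes from oxidative demethylation of the para-related methoxy pair of 8. The allyl–aryl bond of 8 is cut to the Grignard reagent 7 from commercial bromide 6.

**13 ⇒ 12 ⇒ 5 ⇒ 3 ⇒ 1.** The cerium reagent comes from alkenyllithium 12 and iodide 5. Iodide 5 comes from syn-hydrozirconation (via 4) and iodination of alkyne 3, and 3 from methylation of commercial alkyne 1 via acetylide 2.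

Remark on the chemistry (assumption): the sense of induction in step 5 is assigned from the two-point binding model described there, which points to the (R)-configured catalyst for adduct 11; both catalyst antipodes are available, and the antipode is used if the assignment has to be reversed.

Remark: cyclopentadiene (10) is obtained by cracking commercial dicyclopentadiene just before use; this is not counted as a step.

## Roads not taken

**Alternative 1:** (the most obvious) Cut C4–C8 and O–CH3 on the flat ring. The forward key step is 1,2-addition of 13 to the propenyl quinone A1 at the C4 carbonyl to give the tertiary alcohol A2, followed by O-methylation.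
- The regiochemistry is right and the route is short.
- The faces of the C4 carbonyl of A1 are enantiotopic and distinguished only by C3–H versus C5–OMe. No dependable catalytic enantioselective alkenylation of a quinone carbonyl exists, and quinones oxidise the organozinc or titanium reagents that asymmetric additions use.
- A1 is a vinylquinone and prone to self-cycloaddition.
- The chosen plan keeps the same bond-forming reaction but runs it on a substrate whose faces are diastereotopic.

**Alternative 2:** Cut C4–OMe. The forward key step is oxidative dearomatisation of phenol A3 with PhI(OAc)2 (or a chiral aryl iodide with a terminal oxidant) in methanol.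
- The cation A4 is captured by solvent methanol with no chiral information nearby, so high enantioselectivity in this intermolecular para attack is unlikely.
- The charge of A4 is shared with benzylic C7, so attack there competes.
- The electron-rich styrene and propenyl groups are themselves oxidised by the iodine reagent.
- The chosen plan needs no oxidation once the alkenes are in place.

**Alternative 3:** Cut C4–C8 as a cation–alkene union. The forward key step is acid ionisation of quinone monoketal A5 in the presence of (E)-methylisoeugenol A6, capture of the benzylic cation by the C5 oxygen to give hydrobenzofuranone A7, then opening of the C7–O bond and O-methylation.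
- The ionised ketal is a pentadienyl cation spanning C2–C6. Alkenes should bond at its termini C2 and C6 ([5+2] mode, or C2 attack followed by closure of the carbonyl oxygen), not at the central C4.
- Three stereocentres are made to keep one.
- The ring opening needs acid, which ionises C4–OMe.
- The final enol methylation has a regiochemistry problem.
- Nothing controls absolute configuration.

Key step: step 5

## Steps

Step 1
Reactants: 1 4-ethynyl-1,2-dimethoxybenzene
Product: 3 1,2-dimethoxy-4-(prop-1-yn-1-yl)benzene, via lithium (3,4-dimethoxyphenyl)acetylide 2 (not isolated)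
Conditions: n-BuLi, THF, −78 °C; MeI, −78 °C → rt
Reagents that add atoms: iodomethane, CI
Why: Deprotonation of the terminal alkyne and SN2 methylation of the lithium acetylide; no stereochemistry is involved.

Step 2
Reactants: 3 1,2-dimethoxy-4-(prop-1-yn-1-yl)benzene
Product: 5 (E)-4-(2-iodoprop-1-en-1-yl)-1,2-dimethoxybenzene, via alkenylzirconocene chloride 4 (not isolated)
Conditions: Cp2Zr(H)Cl (1.3 equiv), THF, 40 °C; I2, 0 °C
Reagents that add atoms: iodine, II
Why: syn-Hydrozirconation of the aryl methyl alkyne should place zirconium on the methyl-bearing carbon, away from the aryl group, the slight excess of hydride allowing equilibration to this isomer. Iodinolysis of the C–Zr bond with retention gives the (E)-iodide (iodine trans to aryl), which fixes the later (E)-C7=C8 geometry.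

Step 3
Reactants: 6 1-bromo-2,4,5-trimethoxybenzene
Product: 8 1,2,4-trimethoxy-5-(prop-2-en-1-yl)benzene, via (2,4,5-trimethoxyphenyl)magnesium bromide 7 (not isolated)
Conditions: Mg, THF, reflux; allyl bromide, 0 °C → rt
Reagents that add atoms: allyl bromide, C=CCBr
Why: Grignard formation and coupling with allyl bromide; SN2 and SN2′ attack give the same allyl arene.

Step 4
Reactants: 8 1,2,4-trimethoxy-5-(prop-2-en-1-yl)benzene
Product: 9 2-methoxy-5-(prop-2-en-1-yl)cyclohexa-2,5-diene-1,4-dione
Conditions: (NH4)2Ce(NO3)6 (2.5 equiv), MeCN/H2O, 0 °C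
Reagents that add atoms: water, O
Why: Oxidative demethylation by the tetravalent cerium salt converts the para-related methoxy pair into the p-quinone (carbonyl oxygens from water), while the third methoxy group remains as the C5 vinylogous ester. The non-conjugated allyl group should not be attacked.

Step 5
Reactants: 9 2-methoxy-5-(prop-2-en-1-yl)cyclohexa-2,5-diene-1,4-dione; 10 cyclopenta-1,3-diene
Product: 11 (1S,4R,4aS,8aR)-7-methoxy-4a-(prop-2-en-1-yl)-1,4,4a,8a-tetrahydro-1,4-methanonaphthalene-5,8-dione
Conditions: (3aR)-1-(2-methylphenyl)-3,3-diphenyltetrahydro-1H,3H-pyrrolo[1,2-c][1,3,2]oxazaborole (20 mol %), (CF3SO2)2NH (20 mol %), CH2Cl2, −78 °C, dark; Et3N quench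
Reagents that add atoms: none
Why: This is a catalytic enantioselective Diels–Alder reaction of a quinone; the closest known type is the N-protonated oxazaborolidine-catalysed addition of cyclopentadiene and butadienes to 2,5-dialkyl-1,4-benzoquinones. The boron of the cationic catalyst binds the C4 carbonyl oxygen at the lone pair syn to C3–H, and a C3–H···O contact with the ring oxygen of the catalyst holds the quinone against one phenyl group, so that only the face of C2=C3 that is Re at C3 and Si at C2 stays open. Cyclopentadiene adds there in a concerted, asynchronous, suprafacial [4+2] with the bond to the β-carbon C2 more advanced; this closes the bicyclo[2.2.1]heptene ring by cycloaddition and makes the ring fusion cis. Endo orientation, reinforced by the Lewis acid, places the six-membered ring under the new etheno bridge. The four new stereocentres (C2, C3 and the two bridgeheads) are thus fixed relative to each other by the endo suprafacial mode and in the absolute sense by the catalyst. Site selectivity between C2=C3 and C5=C6 is secured by the C5 methoxy group, which makes C5=C6 an electron-rich vinylogous ester. The selectivity most at risk is the face, because it requires binding at the less basic C4 carbonyl; the C3–H contact and the low temperature (no background reaction) are expected to enforce it.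

Step 6
Reactants: 5 (E)-4-(2-iodoprop-1-en-1-yl)-1,2-dimethoxybenzene; 11 (1S,4R,4aS,8aR)-7-methoxy-4a-(prop-2-en-1-yl)-1,4,4a,8a-tetrahydro-1,4-methanonaphthalene-5,8-dione
Product: 14 (1S,4R,4aS,8S,8aR)-8-[(E)-1-(3,4-dimethoxyphenyl)prop-1-en-2-yl]-8-hydroxy-7-methoxy-4a-(prop-2-en-1-yl)-1,4,4a,8a-tetrahydro-1,4-methanonaphthalen-5(8H)-one, via alkenyllithium 12 (not isolated), via alkenylcerium dichloride 13 (not isolated)
Conditions: 5, t-BuLi (2 equiv), Et2O, −78 °C; CeCl3, THF, −78 °C; 11, −78 °C; aq NH4Cl
Reagents that add atoms: none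
Why: Iodine–lithium exchange keeps the alkene geometry, and the weakly basic organocerium adds 1,2 to the C4 carbonyl, because C1=O is a deactivated vinylogous ester next to the quaternary C2. Attack from the convex face, anti to the etheno bridge, puts the alkenyl group cis to C3–H and sets C4 by substrate control.

Step 7
Reactants: 14 (1S,4R,4aS,8S,8aR)-8-[(E)-1-(3,4-dimethoxyphenyl)prop-1-en-2-yl]-8-hydroxy-7-methoxy-4a-(prop-2-en-1-yl)-1,4,4a,8a-tetrahydro-1,4-methanonaphthalen-5(8H)-one
Product: 16 (1S,4R,4aS,8S,8aR)-8-[(E)-1-(3,4-dimethoxyphenyl)prop-1-en-2-yl]-7,8-dimethoxy-4a-(prop-2-en-1-yl)-1,4,4a,8a-tetrahydro-1,4-methanonaphthalen-5(8H)-one, via potassium alkoxide 15 (not isolated)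
Conditions: KH, THF, 0 °C; MeI, 0 °C → rt, dark
Reagents that add atoms: iodomethane, CI
Why: Williamson methylation of the tertiary alkoxide; no carbonyl is β to the alkoxide, so retro-aldol cleavage is not possible and C4 is not touched.

Step 8
Reactants: 16 (1S,4R,4aS,8S,8aR)-8-[(E)-1-(3,4-dimethoxyphenyl)prop-1-en-2-yl]-7,8-dimethoxy-4a-(prop-2-en-1-yl)-1,4,4a,8a-tetrahydro-1,4-methanonaphthalen-5(8H)-one
Product: 17 (4S)-4-[(E)-1-(3,4-dimethoxyphenyl)prop-1-en-2-yl]-4,5-dimethoxy-2-(prop-2-en-1-yl)cyclohexa-2,5-dien-1-one
Conditions: 1,2-dichlorobenzene (dilute), 180 °C, N2 stream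
Reagents that add atoms: none
Why: Retro-Diels–Alder reaction: the bonds from C2 and C3 to the bridgeheads break, cyclopentadiene leaves and the C2=C3 bond returns in conjugation with C1=O, helped by the quaternary C2. The auxiliary stereocentres vanish; C4 is not part of the pericyclic array and keeps its configuration.

Step 9
Reactants: 17 (4S)-4-[(E)-1-(3,4-dimethoxyphenyl)prop-1-en-2-yl]-4,5-dimethoxy-2-(prop-2-en-1-yl)cyclohexa-2,5-dien-1-one
Product: 18 (4S)-4-[(E)-1-(3,4-dimethoxyphenyl)prop-1-en-2-yl]-4,5-dimethoxy-2-[(E)-prop-1-en-1-yl]cyclohexa-2,5-dien-1-one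
Conditions: RuHCl(CO)(PPh3)3 (5 mol %), toluene, 70 °C
Reagents that add atoms: none
Why: Ruthenium hydride insertion and β-hydride elimination move the terminal double bond one position into conjugation with the dienone, as in allylarene-to-propenylarene isomerisation. The E isomer is favoured by conjugation and by A(1,3) strain in the Z isomer; the neutral conditions do not ionise C4–OMe.

## Compound list

1 | 4-ethynyl-1,2-dimethoxybenzene | C#Cc1ccc(OC)c(OC)c1 | starting material
2 | lithium (3,4-dimethoxyphenyl)acetylide | [Li]C#Cc1ccc(OC)c(OC)c1 | intermediate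
3 | 1,2-dimethoxy-4-(prop-1-yn-1-yl)benzene | CC#Cc1ccc(OC)c(OC)c1 | intermediate
4 | chlorobis(cyclopentadienyl)[(E)-1-(3,4-dimethoxyphenyl)prop-1-en-2-yl]zirconium | Cl[Zr](C1C=CC=C1)(C1C=CC=C1)/C(C)=C/c1ccc(OC)c(OC)c1 | intermediate
5 | (E)-4-(2-iodoprop-1-en-1-yl)-1,2-dimethoxybenzene | I/C(C)=C/c1ccc(OC)c(OC)c1 | intermediate
6 | 1-bromo-2,4,5-trimethoxybenzene | COc1cc(OC)c(Br)cc1OC | starting material
7 | (2,4,5-trimethoxyphenyl)magnesium bromide | COc1cc(OC)c([Mg]Br)cc1OC | intermediate
8 | 1,2,4-trimethoxy-5-(prop-2-en-1-yl)benzene | COc1cc(OC)c(CC=C)cc1OC | intermediate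
9 | 2-methoxy-5-(prop-2-en-1-yl)cyclohexa-2,5-diene-1,4-dione | COC1=CC(=O)C(CC=C)=CC1=O | intermediate
10 | cyclopenta-1,3-diene | C1=CC=CC1 | starting material
11 | (1S,4R,4aS,8aR)-7-methoxy-4a-(prop-2-en-1-yl)-1,4,4a,8a-tetrahydro-1,4-methanonaphthalene-5,8-dione (endo adduct) | COC1=CC(=O)[C@]2(CC=C)[C@H](C1=O)[C@@H]3C=C[C@H]2C3 | intermediate
12 | (Z)-[1-(3,4-dimethoxyphenyl)prop-1-en-2-yl]lithium (lithium trans to aryl) | [Li]/C(C)=C/c1ccc(OC)c(OC)c1 | intermediate
13 | dichloro[(E)-1-(3,4-dimethoxyphenyl)prop-1-en-2-yl]cerium | Cl[Ce](Cl)/C(C)=C/c1ccc(OC)c(OC)c1 | intermediate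
14 | (1S,4R,4aS,8S,8aR)-8-[(E)-1-(3,4-dimethoxyphenyl)prop-1-en-2-yl]-8-hydroxy-7-methoxy-4a-(prop-2-en-1-yl)-1,4,4a,8a-tetrahydro-1,4-methanonaphthalen-5(8H)-one | COC1=CC(=O)[C@]2(CC=C)[C@H]([C@]1(O)/C(C)=C/c4ccc(OC)c(OC)c4)[C@@H]3C=C[C@H]2C3 | intermediate
15 | potassium alkoxide of 14 | COC1=CC(=O)[C@]2(CC=C)[C@H]([C@]1([O-])/C(C)=C/c4ccc(OC)c(OC)c4)[C@@H]3C=C[C@H]2C3.[K+] | intermediate
16 | (1S,4R,4aS,8S,8aR)-8-[(E)-1-(3,4-dimethoxyphenyl)prop-1-en-2-yl]-7,8-dimethoxy-4a-(prop-2-en-1-yl)-1,4,4a,8a-tetrahydro-1,4-methanonaphthalen-5(8H)-one | COC1=CC(=O)[C@]2(CC=C)[C@H]([C@]1(OC)/C(C)=C/c4ccc(OC)c(OC)c4)[C@@H]3C=C[C@H]2C3 | intermediate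
17 | (4S)-4-[(E)-1-(3,4-dimethoxyphenyl)prop-1-en-2-yl]-4,5-dimethoxy-2-(prop-2-en-1-yl)cyclohexa-2,5-dien-1-one | C=CCC1=C[C@](OC)(/C(C)=C/c2ccc(OC)c(OC)c2)C(OC)=CC1=O | intermediate
18 | (4S)-4-[(E)-1-(3,4-dimethoxyphenyl)prop-1-en-2-yl]-4,5-dimethoxy-2-[(E)-prop-1-en-1-yl]cyclohexa-2,5-dien-1-one | C/C=C/C1=C[C@](OC)(/C(C)=C/c2ccc(OC)c(OC)c2)C(OC)=CC1=O | target

## Step count and risks

Total: 9 steps. Longest linear sequence: 7 steps (6 → 8 → 9 → 11 → 14 → 16 → 17 → 18); the side branch 1 → 3 → 5 joins at step 6.

**Step 5 (key step).** The catalyst may bind the more basic C1 carbonyl oxygen, or bind C4=O without a firm C3–H contact; either erodes facial selectivity. The trisubstituted C2=C3 bond may also react slowly enough for an uncatalysed pathway to contribute. The fallback gives up catalytic control and the relay. It sets out from 9 and 13: direct 1,2-addition of 13 to the C4 carbonyl of the quinone should give the racemic 2-allyl-4-hydroxy-4-alkenyl-5-methoxycyclohexadienone F1. Methylation (KH, MeI) gives the racemic methyl ether F2, which is resolved by preparative chromatography on a chiral stationary phase. The route is rejoined at 17.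

**Step 6.** The bulky alkenyl reagent may deprotonate C3–H instead of adding, or approach so slowly that addition–elimination at C5 competes. The fallback builds the alkene after the C–C bond, setting out from 11 and acetylide 2:
- The slim acetylide 2 (THF, −78 °C) should add from the same convex face to give the propargylic alcohol F3.
- Hydroxyl-directed trans-hydrostannation ([Cp*RuCl]4 cat., Bu3SnH, CH2Cl2) places tin on the carbon next to the carbinol and gives the (Z)-alkenylstannane F4.
- Methyl–tin exchange with retention (MeI, Pd(PPh3)4, copper thiophene-2-carboxylate, tetrabutylammonium diphenylphosphinate, DMF) returns to 14.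

**Step 8.** At the temperature needed for cycloreversion the triply allylic ether may lose methanol, or the alkenyl group may shift with aromatisation. The fallback changes the relay diene to one whose adducts revert near 110 °C, setting out from 9:
- The same catalysed cycloaddition with 6,6-dimethylfulvene should give the 9-isopropylidene adduct F5.
- Addition of 13 as in step 6 gives the tertiary alcohol F6, and KH/MeI gives the methyl ether F7.
- F7 should release the fulvene in refluxing toluene and return to 17.
- The enantioselectivity of the fulvene cycloaddition would have to be re-established.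

**Step 9.** The double-bond migration may stop short, give some Z isomer, or be slowed by catalyst binding to the dienone. The fallback moves the migration to the tricyclic stage, setting out from 16. The same ruthenium hydride catalyst should give the (E)-propenyl tricycle F8, where the quaternary C2 makes the Z isomer prohibitively strained. Cycloreversion of F8 as in step 8 then gives 18 directly, with the new C2=C3 bond conjugated on both sides (which should lower the temperature needed).

**Step 2.** Hydrozirconation may give some of the regioisomer with zirconium on the aryl-bearing carbon, which leads to an inseparable isomeric iodide. The fallback sets out from 3 and uses electronic regiocontrol. Copper-catalysed protoboration (CuCl, NaOt-Bu, 4,5-bis(diphenylphosphino)-9,9-dimethylxanthene, B2pin2, MeOH, THF) places copper on the aryl-bearing carbon and boron on the methyl-bearing carbon by syn addition, giving the (Z)-alkenylboronate F9. Iododeboronation with retention (NaOH, then I2, THF/H2O) returns to 5.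

## Further compounds

F1 | step 5 | racemic 4-[(E)-1-(3,4-dimethoxyphenyl)prop-1-en-2-yl]-4-hydroxy-5-methoxy-2-(prop-2-en-1-yl)cyclohexa-2,5-dien-1-one | C=CCC1=CC(O)(/C(C)=C/c2ccc(OC)c(OC)c2)C(OC)=CC1=O
F2 | step 5 | racemic 4-[(E)-1-(3,4-dimethoxyphenyl)prop-1-en-2-yl]-4,5-dimethoxy-2-(prop-2-en-1-yl)cyclohexa-2,5-dien-1-one (racemate of 17) | C=CCC1=CC(OC)(/C(C)=C/c2ccc(OC)c(OC)c2)C(OC)=CC1=O
F3 | step 6 | 8-[(3,4-dimethoxyphenyl)ethynyl]-8-hydroxy-7-methoxy-4a-(prop-2-en-1-yl)-1,4,4a,8a-tetrahydro-1,4-methanonaphthalen-5(8H)-one, ring configuration as in 14 | COC1=CC(=O)[C@]2(CC=C)[C@H]([C@]1(O)C#Cc4ccc(OC)c(OC)c4)[C@@H]3C=C[C@H]2C3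
F4 | step 6 | 8-[(Z)-2-(3,4-dimethoxyphenyl)-1-(tributylstannyl)ethenyl]-8-hydroxy-7-methoxy-4a-(prop-2-en-1-yl)-1,4,4a,8a-tetrahydro-1,4-methanonaphthalen-5(8H)-one, ring configuration as in 14 | COC1=CC(=O)[C@]2(CC=C)[C@H]([C@]1(O)/C([Sn](CCCC)(CCCC)CCCC)=C/c4ccc(OC)c(OC)c4)[C@@H]3C=C[C@H]2C3
F5 | step 8 | 7-methoxy-9-(propan-2-ylidene)-4a-(prop-2-en-1-yl)-1,4,4a,8a-tetrahydro-1,4-methanonaphthalene-5,8-dione, endo, configuration as in 11 | COC1=CC(=O)[C@]2(CC=C)[C@H](C1=O)[C@@H]3C=C[C@H]2C3=C(C)C
F6 | step 8 | 8-[(E)-1-(3,4-dimethoxyphenyl)prop-1-en-2-yl]-8-hydroxy-7-methoxy-9-(propan-2-ylidene)-4a-(prop-2-en-1-yl)-1,4,4a,8a-tetrahydro-1,4-methanonaphthalen-5(8H)-one, configuration as in 14 | COC1=CC(=O)[C@]2(CC=C)[C@H]([C@]1(O)/C(C)=C/c4ccc(OC)c(OC)c4)[C@@H]3C=C[C@H]2C3=C(C)C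
F7 | step 8 | 8-[(E)-1-(3,4-dimethoxyphenyl)prop-1-en-2-yl]-7,8-dimethoxy-9-(propan-2-ylidene)-4a-(prop-2-en-1-yl)-1,4,4a,8a-tetrahydro-1,4-methanonaphthalen-5(8H)-one, configuration as in 16 | COC1=CC(=O)[C@]2(CC=C)[C@H]([C@]1(OC)/C(C)=C/c4ccc(OC)c(OC)c4)[C@@H]3C=C[C@H]2C3=C(C)C
F8 | step 9 | 8-[(E)-1-(3,4-dimethoxyphenyl)prop-1-en-2-yl]-7,8-dimethoxy-4a-[(E)-prop-1-en-1-yl]-1,4,4a,8a-tetrahydro-1,4-methanonaphthalen-5(8H)-one, configuration as in 16 | COC1=CC(=O)[C@]2(/C=C/C)[C@H]([C@]1(OC)/C(C)=C/c4ccc(OC)c(OC)c4)[C@@H]3C=C[C@H]2C3
F9 | step 2 | 2-[(Z)-1-(3,4-dimethoxyphenyl)prop-1-en-2-yl]-4,4,5,5-tetramethyl-1,3,2-dioxaborolane (boron trans to aryl) | CC1(C)OB(OC1(C)C)/C(C)=C/c1ccc(OC)c(OC)c1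
A1 | alternative 1 | 2-methoxy-5-[(E)-prop-1-en-1-yl]cyclohexa-2,5-diene-1,4-dione | COC1=CC(=O)C(/C=C/C)=CC1=O
A2 | alternative 1 | racemic 4-[(E)-1-(3,4-dimethoxyphenyl)prop-1-en-2-yl]-4-hydroxy-5-methoxy-2-[(E)-prop-1-en-1-yl]cyclohexa-2,5-dien-1-one | C/C=C/C1=CC(O)(/C(C)=C/c2ccc(OC)c(OC)c2)C(OC)=CC1=O
A3 | alternative 2 | 4-[(E)-1-(3,4-dimethoxyphenyl)prop-1-en-2-yl]-5-methoxy-2-[(E)-prop-1-en-1-yl]phenol | C/C=C/c1cc(/C(C)=C/c2ccc(OC)c(OC)c2)c(OC)cc1O
A4 | alternative 2 | delocalised cation from two-electron oxidation of A3 (benzylic resonance form) | C/C=C/C1=CC(=C(C)[CH+]c2ccc(OC)c(OC)c2)C(OC)=CC1=O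
A5 | alternative 3 | 4,4,5-trimethoxy-2-(prop-2-en-1-yl)cyclohexa-2,5-dien-1-one | C=CCC1=CC(OC)(OC)C(OC)=CC1=O
A6 | alternative 3 | (E)-1,2-dimethoxy-4-(prop-1-en-1-yl)benzene | C/C=C/c1ccc(OC)c(OC)c1
A7 | alternative 3 | 2-(3,4-dimethoxyphenyl)-3a-methoxy-3-methyl-5-(prop-2-en-1-yl)-3,3a-dihydro-1-benzofuran-6(2H)-one (racemic, diastereomer mixture) | C=CCC1=CC2(OC)C(C)C(c3ccc(OC)c(OC)c3)OC2=CC1=O
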